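**Plan**
- Retrosynthesis: remove the two esters (O8 propionyl, O11 acetyl), return C8 to the ketone, and open the seven-membered ring at C1–C10. Guaiane numbering is used: C1 ring-fusion CH, C2 CH2, C3 C=O, C4=C5, C6 CH2, C7 CH bearing C11, C8 CH–O, C9 CH2, C10 CH–CH3.
- Enabling feature: C1 is the γ-carbon of the C3=O/C4=C5 cyclopentenone and C10 is β to the C8 oxygen, so a C1 dienolate can add to a C8 (E)-propenyl ketone and close the seven-membered ring.
- The open precursor is cut at C8–C9 (thioester + propenylboronic acid), at C6–C7 (imide dienolate + allylic bromide) and at C5–C6 (β-bromo enone + hydroxymethylstannane).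
- Forward: the five-membered ring comes from 2-methylcyclopentane-1,3-dione; the chain is grown from C5 (C6, then C7/C11, then C8–C10); the seven-membered ring closes in step 10; reduction and two acylations follow.
- Stereochemistry: C7 from the (R)-4-benzyloxazolidinone-directed alkylation; C10 and C1 from C7 in the ring closure; C8 from hydride attack anti to the C7 side chain.

Key step: step 10

Assumption: in the 8-oxo bicycle formed in the key step, the arrangement of the target (C10 methyl cis to the C7 side chain and cis to H-1) is taken to be the thermodynamically favoured one, so that equilibration at C1 and, by retro-Michael/Michael reaction, at C10 works for the route.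

**Step 1**
Reactants: 1 2-methylcyclopentane-1,3-dione
Product: 2 3-bromo-2-methylcyclopent-2-en-1-one
Conditions: (COBr)2, DMF (cat.), CH2Cl2, 0 °C → rt
Reagents that add atoms: oxalyl bromide, BrC(=O)C(=O)Br
Why: Vilsmeier-type activation of the enolised 1,3-dione followed by bromide addition–elimination is the standard route to β-halo enones, and the symmetric dione allows only one product.

**Step 2**
Reactants: 2 3-bromo-2-methylcyclopent-2-en-1-one
Product: 3 3-(hydroxymethyl)-2-methylcyclopent-2-en-1-one
Conditions: Bu3SnCH2OH, Pd(PPh3)4 (5 mol %), 1,4-dioxane, 90 °C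
Reagents that add atoms: (tributylstannyl)methanol, OC[Sn](CCCC)(CCCC)CCCC
Why: Stille coupling of the electron-poor vinyl bromide places the future C6 unambiguously on the enone β-carbon, whereas radical bromination of 2,3-dimethylcyclopent-2-enone is expected to attack the ring CH2 (the future C1) in preference to the 3-methyl group.

**Step 3**
Reactants: 3 3-(hydroxymethyl)-2-methylcyclopent-2-en-1-one
Product: 4 3-(bromomethyl)-2-methylcyclopent-2-en-1-one
Conditions: CBr4, PPh3, CH2Cl2, 0 °C
Reagents that add atoms: carbon tetrabromide, BrC(Br)(Br)Br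
Why: The Appel reaction converts the primary allylic alcohol into the bromide under neutral conditions that leave the enone untouched; the bromide should be used directly.

**Step 4**
Reactants: 5 (R)-4-benzyloxazolidin-2-one; 6 3-methylbut-2-enoyl chloride
Product: 8 (R)-4-benzyl-3-(3-methylbut-2-enoyl)oxazolidin-2-one, via lithium oxazolidinide 7 (not isolated)
Conditions: n-BuLi, THF, −78 °C; then 6, −78 → 0 °C
Reagents that add atoms: none
Why: N-Acylation of the lithiated oxazolidinone by the acid chloride is the standard way to load the auxiliary.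

**Step 5**
Reactants: 8 (R)-4-benzyl-3-(3-methylbut-2-enoyl)oxazolidin-2-one; 4 3-(bromomethyl)-2-methylcyclopent-2-en-1-one
Product: 10 (4R)-4-benzyl-3-[(2R)-3-methyl-2-[(2-methyl-3-oxocyclopent-1-en-1-yl)methyl]but-3-enoyl]oxazolidin-2-one, via sodium dienolate 9 (not isolated)
Conditions: NaN(SiMe3)2, THF, −78 °C; then 4, −78 → −40 °C
Reagents that add atoms: none
Why: Evans alkylation in its deconjugative form: the chelated (Z)-dienolate reacts at its α-carbon with the allylic bromide on the face opposite the benzyl group of the (R)-auxiliary, which sets C7 and leaves an isopropenyl group as the future C11.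

**Step 6**
Reactants: 10 (4R)-4-benzyl-3-[(2R)-3-methyl-2-[(2-methyl-3-oxocyclopent-1-en-1-yl)methyl]but-3-enoyl]oxazolidin-2-one
Product: 11 (4R)-4-benzyl-3-[(2R)-3-hydroxy-3-methyl-2-[(2-methyl-3-oxocyclopent-1-en-1-yl)methyl]butanoyl]oxazolidin-2-one
Conditions: Co(acac)2 (20 mol %), PhSiH3, O2 (1 atm), THF, rt
Reagents that add atoms: dioxygen, O=O
Why: Mukaiyama hydration (hydrogen-atom transfer to the 1,1-disubstituted alkene, then trapping by O2) should give the tertiary C11 alcohol in the Markovnikov sense while the hindered tetrasubstituted enone stays inert; the oxygen is introduced only now because an imide enolate carrying a β-silyloxy group would be prone to β-elimination.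

**Step 7**
Reactants: 11 (4R)-4-benzyl-3-[(2R)-3-hydroxy-3-methyl-2-[(2-methyl-3-oxocyclopent-1-en-1-yl)methyl]butanoyl]oxazolidin-2-one
Product: 12 S-ethyl (2R)-3-hydroxy-3-methyl-2-[(2-methyl-3-oxocyclopent-1-en-1-yl)methyl]butanethioate
Conditions: EtSH (excess), n-BuLi, THF, 0 °C
Reagents that add atoms: ethanethiol, CCS
Why: Thiolysis of the N-acyl oxazolidinone by lithium ethanethiolate at the exocyclic carbonyl releases the auxiliary, and the weakly basic thiolate should neither epimerise C7 nor trigger retro-aldol cleavage of the β-hydroxy carbonyl unit.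

**Step 8**
Reactants: 12 S-ethyl (2R)-3-hydroxy-3-methyl-2-[(2-methyl-3-oxocyclopent-1-en-1-yl)methyl]butanethioate
Product: 13 S-ethyl (2R)-3-methyl-2-[(2-methyl-3-oxocyclopent-1-en-1-yl)methyl]-3-(triethylsilyloxy)butanethioate
Conditions: Et3SiOTf, 2,6-lutidine, CH2Cl2, −78 → 0 °C
Reagents that add atoms: triethylsilyl trifluoromethanesulfonate, CC[Si](CC)(CC)OS(=O)(=O)C(F)(F)F
Why: Silylation of the tertiary alcohol by the silyl triflate (standard for hindered alcohols) masks O11 against oxa-Michael addition and retro-aldol cleavage in the base-mediated ring closure.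

**Step 9**
Reactants: 13 S-ethyl (2R)-3-methyl-2-[(2-methyl-3-oxocyclopent-1-en-1-yl)methyl]-3-(triethylsilyloxy)butanethioate; 14 (E)-prop-1-enylboronic acid
Product: 15 2-methyl-3-[(2R,4E)-3-oxo-2-[2-(triethylsilyloxy)propan-2-yl]hex-4-en-1-yl]cyclopent-2-en-1-one
Conditions: Pd2(dba)3 (2.5 mol %), P(2-furyl)3 (10 mol %), Cu(O2C-2-thienyl) (1.5 equiv), THF, 50 °C
Reagents that add atoms: none
Why: Liebeskind–Srogl coupling acylates the alkenylboronic acid with the thioester under neutral conditions, so the (E)-enone should form with retention of alkene geometry and without touching the cyclopentenone or C7.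

**Step 10**
Reactants: 15 2-methyl-3-[(2R,4E)-3-oxo-2-[2-(triethylsilyloxy)propan-2-yl]hex-4-en-1-yl]cyclopent-2-en-1-one
Product: 18 (1R,7R,10S)-11-(triethylsilyloxy)guai-4-ene-3,8-dione, via potassium C1-dienolate 16 (not isolated), via potassium C8-enolate 17 (not isolated)
Conditions: KOt-Bu (0.3 equiv), t-BuOH/THF 1:5 (0.01 M), 0 °C → rt
Reagents that add atoms: none
Why: Proposed new method: catalytic tert-butoxide in a protic medium equilibrates the enolisable positions of 15, and only the extended dienolate 16, formed by deprotonation at C1 (γ-carbon of the C3=O/C4=C5 enone), can reach C10, the β-carbon of the (E)-propenyl ketone; conjugate addition gives enolate 17, whose protonation at C9 by tert-butanol leaves the C8 ketone beside the restored tetrasubstituted enone. The closest known chemistry is the base-mediated vinylogous Michael addition of cyclic enone dienolates (dimerisation of 3-methylcycloalkenones, intramolecular closures to six-membered rings); a seven-membered closure of this kind has no direct precedent. The ring closes in the 7-endo-trig mode through the s-trans enone, whereas the rival closures are 5-endo-trig (from C6), eight-membered (from C2), or go through C4 to a non-conjugated quaternary adduct that can revert by retro-Michael reaction. C10 should be set relative to C7 in a chair-like transition state with the bulky C7 side chain pseudo-equatorial and the methyl of the (E)-alkene anti to C5 across the forming bond; C1 forms with C2 trans to that methyl (H-1 cis to CH3) and can correct itself by γ-deprotonation and reprotonation. The step needs γ-regioselectivity and must avoid enolisation at C7 (epimerisation, loss of triethylsilanolate); the tertiary, neopentyl-like C7–H should be the slowest proton to be removed, and high dilution suppresses intermolecular addition through C6.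

**Step 11**
Reactants: 18 (1R,7R,10S)-11-(triethylsilyloxy)guai-4-ene-3,8-dione
Product: 19 (1R,7S,8R,10S)-8-hydroxy-11-(triethylsilyloxy)guai-4-en-3-one
Conditions: LiBH(s-Bu)3 (1.1 equiv), THF, −78 °C; H2O
Reagents that add atoms: none
Why: Ketone reduction by a bulky trialkylborohydride should deliver hydride to C8 from the face opposite the C7 side chain and the C10 methyl, giving the 7,8-cis alcohol, while the less electrophilic conjugated C3 carbonyl should survive one equivalent at −78 °C.

**Step 12**
Reactants: 19 (1R,7S,8R,10S)-8-hydroxy-11-(triethylsilyloxy)guai-4-en-3-one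
Product: 20 (1R,7S,8R,10S)-3-oxo-11-(triethylsilyloxy)guai-4-en-8-yl propanoate
Conditions: (EtCO)2O, Et3N, DMAP (cat.), CH2Cl2, rt
Reagents that add atoms: propanoic anhydride, CCC(=O)OC(=O)CC
Why: DMAP-catalysed (Steglich-type) acylation of the only free hydroxyl group, a secondary alcohol, installs the propionate with no selectivity issue.

**Step 13**
Reactants: 20 (1R,7S,8R,10S)-3-oxo-11-(triethylsilyloxy)guai-4-en-8-yl propanoate
Product: 21 (1R,7S,8R,10S)-11-hydroxy-3-oxoguai-4-en-8-yl propanoate
Conditions: HF·pyridine, pyridine, THF, 0 °C → rt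
Reagents that add atoms: none
Why: Fluoride-mediated desilylation under buffered acidic conditions frees the tertiary alcohol without forming an alkoxide, which avoids propionyl migration from O8 to O11.

**Step 14**
Reactants: 21 (1R,7S,8R,10S)-11-hydroxy-3-oxoguai-4-en-8-yl propanoate
Product: 22 (1R,7S,8R,10S)-11-acetoxy-3-oxoguai-4-en-8-yl propanoate (target, CNP0288556.1)
Conditions: Ac2O, Et3N, DMAP, CH2Cl2, rt → 35 °C
Reagents that add atoms: acetic anhydride, CC(=O)OC(C)=O
Why: DMAP-catalysed acetylation with acetic anhydride (Steglich conditions, which also acylate tertiary alcohols) esterifies O11 and completes the target.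

**Compound list**
1 | 2-methylcyclopentane-1,3-dione | CC1C(=O)CCC1=O | starting material
2 | 3-bromo-2-methylcyclopent-2-en-1-one | CC1=C(Br)CCC1=O | intermediate
3 | 3-(hydroxymethyl)-2-methylcyclopent-2-en-1-one | CC1=C(CO)CCC1=O | intermediate
4 | 3-(bromomethyl)-2-methylcyclopent-2-en-1-one | CC1=C(CBr)CCC1=O | intermediate
5 | (R)-4-benzyloxazolidin-2-one | O=C1N[C@H](Cc2ccccc2)CO1 | starting material
6 | 3-methylbut-2-enoyl chloride | CC(C)=CC(Cl)=O | starting material
7 | lithium (4R)-4-benzyl-2-oxooxazolidin-3-ide (not isolated) | [Li+].O=C1[N-][C@H](Cc2ccccc2)CO1 | intermediate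
8 | (R)-4-benzyl-3-(3-methylbut-2-enoyl)oxazolidin-2-one | CC(C)=CC(=O)N1[C@H](Cc2ccccc2)COC1=O | intermediate
9 | sodium (1Z)-1-[(4R)-4-benzyl-2-oxooxazolidin-3-yl]-3-methylbuta-1,3-dien-1-olate (not isolated) | [Na+].C=C(C)/C=C(\[O-])N1[C@H](Cc2ccccc2)COC1=O | intermediate
10 | (4R)-4-benzyl-3-[(2R)-3-methyl-2-[(2-methyl-3-oxocyclopent-1-en-1-yl)methyl]but-3-enoyl]oxazolidin-2-one | CC1=C(C[C@@H](C(=O)N2[C@H](Cc3ccccc3)COC2=O)C(C)=C)CCC1=O | intermediate
11 | (4R)-4-benzyl-3-[(2R)-3-hydroxy-3-methyl-2-[(2-methyl-3-oxocyclopent-1-en-1-yl)methyl]butanoyl]oxazolidin-2-one | CC1=C(C[C@@H](C(=O)N2[C@H](Cc3ccccc3)COC2=O)C(C)(C)O)CCC1=O | intermediate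
12 | S-ethyl (2R)-3-hydroxy-3-methyl-2-[(2-methyl-3-oxocyclopent-1-en-1-yl)methyl]butanethioate | CC1=C(C[C@@H](C(=O)SCC)C(C)(C)O)CCC1=O | intermediate
13 | S-ethyl (2R)-3-methyl-2-[(2-methyl-3-oxocyclopent-1-en-1-yl)methyl]-3-(triethylsilyloxy)butanethioate | CC1=C(C[C@@H](C(=O)SCC)C(C)(C)O[Si](CC)(CC)CC)CCC1=O | intermediate
14 | (E)-prop-1-enylboronic acid | C/C=C/B(O)O | starting material
15 | 2-methyl-3-[(2R,4E)-3-oxo-2-[2-(triethylsilyloxy)propan-2-yl]hex-4-en-1-yl]cyclopent-2-en-1-one (key-step precursor) | CC1=C(C[C@@H](C(=O)/C=C/C)C(C)(C)O[Si](CC)(CC)CC)CCC1=O | intermediate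
16 | potassium 2-methyl-3-[(2R,4E)-3-oxo-2-[2-(triethylsilyloxy)propan-2-yl]hex-4-en-1-yl]cyclopenta-1,3-dien-1-olate (C1 dienolate of 15, not isolated) | [K+].CC1=C([O-])CC=C1C[C@@H](C(=O)/C=C/C)C(C)(C)O[Si](CC)(CC)CC | intermediate
17 | potassium C8-enolate (C8–O−, C8=C9) of dione 18 (ring-closed Michael adduct, not isolated) | [K+].[O-]C1=C[C@H](C)[C@H]2CC(=O)C(C)=C2C[C@@H]1C(C)(C)O[Si](CC)(CC)CC | intermediate
18 | (1R,7R,10S)-11-(triethylsilyloxy)guai-4-ene-3,8-dione (H-1, CH3-10 and the C7 side chain on one face) | O=C1C[C@H](C)[C@H]2CC(=O)C(C)=C2C[C@@H]1C(C)(C)O[Si](CC)(CC)CC | intermediate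
19 | (1R,7S,8R,10S)-8-hydroxy-11-(triethylsilyloxy)guai-4-en-3-one (8-OH cis to the C7 side chain) | O[C@@H]1C[C@H](C)[C@H]2CC(=O)C(C)=C2C[C@@H]1C(C)(C)O[Si](CC)(CC)CC | intermediate
20 | (1R,7S,8R,10S)-3-oxo-11-(triethylsilyloxy)guai-4-en-8-yl propanoate | CCC(=O)O[C@@H]1C[C@H](C)[C@H]2CC(=O)C(C)=C2C[C@@H]1C(C)(C)O[Si](CC)(CC)CC | intermediate
21 | (1R,7S,8R,10S)-11-hydroxy-3-oxoguai-4-en-8-yl propanoate | CCC(=O)O[C@@H]1C[C@H](C)[C@H]2CC(=O)C(C)=C2C[C@@H]1C(C)(C)O | intermediate
22 | (1R,7S,8R,10S)-11-acetoxy-3-oxoguai-4-en-8-yl propanoate (CNP0288556.1) | CCC(=O)O[C@@H]1C[C@H](C)[C@H]2CC(=O)C(C)=C2C[C@@H]1C(C)(C)OC(C)=O | target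

**Step count**
Total step count: 14. Longest linear sequence: 13 steps (steps 1–3 and 5–14, from 1 to 22).

**Steps most likely to fail**

1. Step 10 (new method). Proton transfer at C7 (epimerisation, then loss of triethylsilanolate) or closure through C4 may outrun the C1–C10 closure, intermolecular addition through C6 may compete, and facial selectivity at C10 may be low. The fallback sets out from thioester 13 and returns at 18; each operation is an established reaction type, although this particular closure would be equally new.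
   - Soft enolisation of the cyclopentenone (t-BuMe2SiOTf, Et3N, CH2Cl2) would give the silyloxycyclopentadiene thioester F1; 1,5-hydrogen shifts make the C1-nucleophilic 1-silyloxy-1,3-diene available.
   - Thioester–boronic acid coupling with 14 under the conditions of step 9 would give the silyl dienol ether enone F2.
   - Me2AlCl in CH2Cl2 at −78 °C would then close the ring by an intramolecular vinylogous Mukaiyama–Michael addition, a Lewis-acid-mediated reaction type that has been used to close medium rings. Aqueous work-up would deliver 18, and no free enolate is ever generated next to the silyloxy group.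

2. Step 11. The hydride may lose chemoselectivity and attack the C3 carbonyl of the enone as well. The fallback sets out from 18 and returns at 19.
   - Excess LiBH(s-Bu)3 (THF, −78 → 0 °C) would reduce both carbonyl groups, C8 still from the face anti to the C7 side chain, to the 3,8-diol F3 (mixture at C3).
   - MnO2 in CH2Cl2 would then reoxidise only the allylic C3 alcohol and return the enone.

3. Step 5. Proton transfer from the acidic γ-bromo enone to the dienolate, or attack of the dienolate on the enone, may compete with the substitution. The fallback masks the enone; it sets out from bromide 4 (and dienolate 9) and returns at 10.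
   - i-Bu2AlH (CH2Cl2, −78 °C) would reduce 4 to the bromo allylic alcohol F4.
   - t-BuMe2SiOTf/2,6-lutidine would give the silyl ether F5, a simple, non-acidic allylic bromide.
   - Alkylation of dienolate 9 with F5 under the conditions of step 5 would give imide F6 (both C3 epimers).
   - HF·pyridine would free the allylic alcohol F7, and MnO2 would oxidise it to 10.

**Further compounds**
F1 | step 10 | S-ethyl (2R)-2-{[3-(tert-butyldimethylsilyloxy)-2-methylcyclopenta-1,3-dien-1-yl]methyl}-3-methyl-3-(triethylsilyloxy)butanethioate | CC1=C(O[Si](C)(C)C(C)(C)C)CC=C1C[C@@H](C(=O)SCC)C(C)(C)O[Si](CC)(CC)CC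
F2 | step 10 | (2E,5R)-5-{[3-(tert-butyldimethylsilyloxy)-2-methylcyclopenta-1,3-dien-1-yl]methyl}-6-methyl-6-(triethylsilyloxy)hept-2-en-4-one | CC1=C(O[Si](C)(C)C(C)(C)C)CC=C1C[C@@H](C(=O)/C=C/C)C(C)(C)O[Si](CC)(CC)CC
F3 | step 11 | (1R,7S,8R,10S)-11-(triethylsilyloxy)guai-4-ene-3,8-diol (C3 epimers) | O[C@@H]1C[C@H](C)[C@H]2CC(O)C(C)=C2C[C@@H]1C(C)(C)O[Si](CC)(CC)CC
F4 | step 5 | 3-(bromomethyl)-2-methylcyclopent-2-en-1-ol (racemic) | CC1=C(CBr)CCC1O
F5 | step 5 | {[3-(bromomethyl)-2-methylcyclopent-2-en-1-yl]oxy}(tert-butyl)dimethylsilane (racemic) | CC1=C(CBr)CCC1O[Si](C)(C)C(C)(C)C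
F6 | step 5 | (4R)-4-benzyl-3-[(2R)-2-{[3-(tert-butyldimethylsilyloxy)-2-methylcyclopent-1-en-1-yl]methyl}-3-methylbut-3-enoyl]oxazolidin-2-one (C3 epimers) | CC1=C(C[C@@H](C(=O)N2[C@H](Cc3ccccc3)COC2=O)C(C)=C)CCC1O[Si](C)(C)C(C)(C)C
F7 | step 5 | (4R)-4-benzyl-3-[(2R)-2-[(3-hydroxy-2-methylcyclopent-1-en-1-yl)methyl]-3-methylbut-3-enoyl]oxazolidin-2-one (C3 epimers) | CC1=C(C[C@@H](C(=O)N2[C@H](Cc3ccccc3)COC2=O)C(C)=C)CCC1O
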